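Target: two benzophenones joined by one CH2. Numbering used: in rings A (left) and A' (right) C1 bears OCH3, C3 and C5 bear OH, C4 the ketone carbon and C6 the CH2 bridge; ring B (4,6-dihydroxy-2-methylphenyl) and ring B' (4-hydroxy-6-methoxy-2-methylphenyl) are bound to the ketone through C1. There is no stereocenter.
Feature the strategy rests on: each ketone carbon lies between two aryl carbons that both have two ortho substituents (C4 of ring A' between the C3 and C5 oxygens, C1 of ring B' between C2–CH3 and C6–OCH3). The carbonyl is therefore brought in as CO between an aryl iodide and an arylboronic acid, making C4(A')–C(=O) and C(=O)–C1(B') in one operation. Rings A and A' are identical, so one iodide serves both halves.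
Retro order: (a) the three benzyl ethers on rings B and B' by hydrogenolysis; (b) the C6(A)–CH2 bond, by attack of the free ring A of the left ketone on the ortho-quinone methide released from the C6-aminomethyl right ketone; (c) each ketone into iodide + CO + boronic acid.
Protecting groups: the ring A/A' oxygens travel as methoxymethyl (MOM) ethers, which direct the lithiation that gives the iodide and leave with acid; the ring B/B' oxygens travel as benzyl ethers, so only rings A and A' are free phenols when the halves are joined.
No ring is formed; the benzene rings come from 5-methoxyresorcinol (A, A'), 2-bromo-3-methylanisole (B') and orcinol (B).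

Key step: step 6

Step 1
Reactants: 1 5-methoxyresorcinol
Product: 2 1-methoxy-3,5-bis(methoxymethoxy)benzene
Conditions: NaH (2.4 equiv), MOMCl (2.4 equiv), DMF, 0 °C to rt
Reagents that add atoms: chloromethyl methyl ether, COCCl
Why: Williamson-type O-alkylation of both phenoxides by the reactive α-chloro ether (MOM protection), the hard electrophile favouring O- over C-alkylation.

Step 2
Reactants: 2 1-methoxy-3,5-bis(methoxymethoxy)benzene
Product: 4 2-iodo-5-methoxy-1,3-bis(methoxymethoxy)benzene, via aryllithium 3 (not isolated)
Conditions: n-BuLi (1.1 equiv), THF, 0 °C; then iodine in THF, −78 °C to rt; aq. Na2S2O3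
Reagents that add atoms: iodine, [I][I]; n-butyllithium, [Li]CCCC (its lithium stays only in 3)
Why: Directed ortho-metalation: the C–H between the two chelating OMOM groups is removed in preference to the C–H flanked by OMOM and OCH3, and iodine quenches the aryllithium at that carbon.

Step 3
Reactants: 5 2-bromo-3-methylanisole
Product: 7 4-bromo-3-methoxy-5-methylphenol, via arylboronic pinacol ester 6 (not isolated)
Conditions: [Ir(OMe)(cod)]2 (1.5 mol %), 4,4'-di-tert-butyl-2,2'-bipyridine (3 mol %), B2pin2 (0.7 equiv), THF, 80 °C; evaporate; then KHSO5 (as 2KHSO5·KHSO4·K2SO4), acetone–H2O, rt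
Reagents that add atoms: bis(pinacolato)diboron, CC1(C)OB(OC1(C)C)B1OC(C)(C)C(C)(C)O1 (its boryl group stays only in 6); potassium peroxymonosulfate, [K+].OOS(=O)(=O)[O-] (hydroxyl oxygen of 7)
Why: One-pot iridium-catalysed C–H borylation/oxidation: borylation is governed by sterics and in this 1,2,3-trisubstituted benzene takes the only C–H without an ortho neighbour (para to bromine), the C–Br bond is inert to the catalyst, and KHSO5 turns the C–B bond into C–OH at the same carbon.

Step 4
Reactants: 7 4-bromo-3-methoxy-5-methylphenol
Product: 8 5-(benzyloxy)-2-bromo-1-methoxy-3-methylbenzene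
Conditions: BnBr (1.2 equiv), K2CO3 (2 equiv), DMF, rt
Reagents that add atoms: benzyl bromide, BrCc1ccccc1
Why: Williamson ether synthesis on the unhindered phenoxide.

Step 5
Reactants: 8 5-(benzyloxy)-2-bromo-1-methoxy-3-methylbenzene
Product: 11 [4-(benzyloxy)-2-methoxy-6-methylphenyl]boronic acid, via aryllithium 9 (not isolated), via lithium aryltriisopropoxyborate 10 (not isolated)
Conditions: n-BuLi (1.05 equiv), THF, −78 °C; B(OiPr)3 (1.5 equiv), −78 °C to rt; 1 M HCl, 0 °C
Reagents that add atoms: triisopropyl borate, CC(C)OB(OC(C)C)OC(C)C; water, O; n-butyllithium, [Li]CCCC (its lithium stays only in 9 and 10)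
Why: Bromine–lithium exchange at −78 °C outruns benzylic deprotonation, the aryllithium is captured by the borate ester, and cold dilute acid hydrolyses the ate complex to the boronic acid with little protodeboronation.

Step 6
Reactants: 4 2-iodo-5-methoxy-1,3-bis(methoxymethoxy)benzene; 11 [4-(benzyloxy)-2-methoxy-6-methylphenyl]boronic acid (2 equiv); 12 carbon monoxide
Product: 13 [4-(benzyloxy)-2-methoxy-6-methylphenyl][4-methoxy-2,6-bis(methoxymethoxy)phenyl]methanone
Conditions: [PdCl2(IPr)(3-chloropyridine)] (5 mol %; IPr = 1,3-bis(2,6-diisopropylphenyl)imidazol-2-ylidene), Cs2CO3 (3 equiv), chlorobenzene, CO (4 bar), 80 °C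
Reagents that add atoms: none
Why: Carbonylative Suzuki–Miyaura coupling, the closest precedent being the palladium–N-heterocyclic carbene catalysed three-component ketone synthesis from ortho-disubstituted aryl iodides. The divalent palladium precatalyst is reduced in the flask to zerovalent palladium–IPr, which inserts into the C–I bond of 4; CO then inserts into the crowded aryl–palladium bond to give the aroyl complex, the carbonate-activated boronate of 11 transmetalates, and reductive elimination forms the C4(ring A')–C(=O) and C(=O)–C1(ring B') bonds of 13. No ring is closed and no stereocenter is made. The selectivity needed is ketone over direct biaryl coupling: the two ortho OMOM groups of 4 hold back transmetalation at the aryl–palladium stage far more than they hold back CO insertion, and CO pressure together with the bulky IPr ligand moves the aryl complex on to the aroyl complex before boron arrives. Excess 11 covers loss by protodeboronation, and because every oxygen is etherified no phenoxide can intercept the aroyl complex.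

Step 7
Reactants: 13 [4-(benzyloxy)-2-methoxy-6-methylphenyl][4-methoxy-2,6-bis(methoxymethoxy)phenyl]methanone
Product: 14 [4-(benzyloxy)-2-methoxy-6-methylphenyl](2,6-dihydroxy-4-methoxyphenyl)methanone
Conditions: HCl (cat., 3 M in MeOH), MeOH–THF, 45 °C
Reagents that add atoms: none
Why: Acid-catalysed acetal exchange removes both MOM ethers while benzyl and methyl ethers are inert, and the methanol solvent traps the methoxymethyl cation as dimethoxymethane so that it does not alkylate the freed ring A'.

Step 8
Reactants: 14 [4-(benzyloxy)-2-methoxy-6-methylphenyl](2,6-dihydroxy-4-methoxyphenyl)methanone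
Product: 15 [4-(benzyloxy)-2-methoxy-6-methylphenyl]{3-[(dimethylamino)methyl]-2,6-dihydroxy-4-methoxyphenyl}methanone
Conditions: CH2=NMe2+ I− (1.0 equiv), K2CO3 (1.0 equiv), CH2Cl2, 0 °C to rt; used without chromatography
Reagents that add atoms: N,N-dimethylmethyleneiminium iodide, C=[N+](C)C.[I-]
Why: Mannich reaction of a phenoxide with a preformed iminium salt: only ring A' carries free hydroxyls, its C2 and C6 are equivalent so one regioisomer results, and one equivalent at low temperature should hold the reaction at monoaminomethylation.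

Step 9
Reactants: 16 orcinol
Product: 17 1,3-bis(benzyloxy)-5-methylbenzene
Conditions: BnBr (2.3 equiv), K2CO3 (3 equiv), DMF, 60 °C
Reagents that add atoms: benzyl bromide, BrCc1ccccc1
Why: Twofold Williamson ether synthesis, O-alkylation prevailing with carbonate in a dipolar aprotic solvent.

Step 10
Reactants: 17 1,3-bis(benzyloxy)-5-methylbenzene
Product: 18 1,5-bis(benzyloxy)-2-bromo-3-methylbenzene
Conditions: NBS (1.0 equiv), MeCN, 0 °C, dark
Reagents that add atoms: N-bromosuccinimide, O=C1CCC(=O)N1Br
Why: Electrophilic aromatic bromination goes para to one benzyloxy group and ortho to the methyl group, as in 3,5-dialkoxytoluenes generally, because the site between the two ether groups is more crowded; polar solvent and darkness exclude benzylic radical bromination.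

Step 11
Reactants: 18 1,5-bis(benzyloxy)-2-bromo-3-methylbenzene
Product: 21 [2,4-bis(benzyloxy)-6-methylphenyl]boronic acid, via aryllithium 19 (not isolated), via lithium aryltriisopropoxyborate 20 (not isolated)
Conditions: n-BuLi (1.05 equiv), THF, −78 °C; B(OiPr)3 (1.5 equiv), −78 °C to rt; 1 M HCl, 0 °C
Reagents that add atoms: triisopropyl borate, CC(C)OB(OC(C)C)OC(C)C; water, O; n-butyllithium, [Li]CCCC (its lithium stays only in 19 and 20)
Why: Bromine–lithium exchange, borate capture and hydrolysis as in step 5, the aryllithium being kept at −78 °C so that the ortho benzyl ether does not rearrange.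

Step 12
Reactants: 4 2-iodo-5-methoxy-1,3-bis(methoxymethoxy)benzene; 21 [2,4-bis(benzyloxy)-6-methylphenyl]boronic acid (2 equiv); 12 carbon monoxide
Product: 22 [2,4-bis(benzyloxy)-6-methylphenyl][4-methoxy-2,6-bis(methoxymethoxy)phenyl]methanone
Conditions: [PdCl2(IPr)(3-chloropyridine)] (5 mol %), Cs2CO3 (3 equiv), chlorobenzene, CO (4 bar), 80 °C
Reagents that add atoms: none
Why: The same carbonylative Suzuki–Miyaura coupling as in step 6, with the same iodide and the ring B boronic acid, forms the C4(ring A)–C(=O) and C(=O)–C1(ring B) bonds of the left ketone.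

Step 13
Reactants: 22 [2,4-bis(benzyloxy)-6-methylphenyl][4-methoxy-2,6-bis(methoxymethoxy)phenyl]methanone
Product: 23 [2,4-bis(benzyloxy)-6-methylphenyl](2,6-dihydroxy-4-methoxyphenyl)methanone
Conditions: HCl (cat., 3 M in MeOH), MeOH–THF, 45 °C
Reagents that add atoms: none
Why: Acid-catalysed methanolysis of the two MOM acetals as in step 7, leaving both benzyl ethers of ring B in place.

Step 14
Reactants: 15 [4-(benzyloxy)-2-methoxy-6-methylphenyl]{3-[(dimethylamino)methyl]-2,6-dihydroxy-4-methoxyphenyl}methanone; 23 [2,4-bis(benzyloxy)-6-methylphenyl](2,6-dihydroxy-4-methoxyphenyl)methanone (2 equiv)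
Product: 25 tri-O-benzyl target (ring B 4,6-di-O-benzyl; ring B' 4-O-benzyl), via ortho-quinone methide 24 (not isolated)
Conditions: 1,4-dioxane, 90 °C, slow addition of 15 to 23, N2 sweep; excess 23 recovered
Reagents that add atoms: none
Why: ortho-Quinone methide alkylation (retro-Mannich elimination, then Friedel–Crafts-type conjugate addition): heat expels dimethylamine from the ortho-hydroxybenzylamine 15, and the methide carbon of 24 is attacked by C6 of ring A of 23, the only free-phenol ring offered in excess, while the benzylated rings B and B' stay inert; excess 23 and slow addition hold back self-condensation.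

Step 15
Reactants: 25 tri-O-benzyl target
Product: 26 (3-{[3-(2,4-dihydroxy-6-methylbenzoyl)-2,4-dihydroxy-6-methoxyphenyl]methyl}-2,6-dihydroxy-4-methoxyphenyl)(4-hydroxy-2-methoxy-6-methylphenyl)methanone (target)
Conditions: H2 (1 atm), Pd/C (10 %), EtOAc–MeOH, rt
Reagents that add atoms: none
Why: Hydrogenolysis of the three aryl benzyl ethers; the hindered, hydrogen-bonded diaryl ketones and the diarylmethane bridge should not be reduced at 1 atm and rt.

Compound list
1 | 5-methoxyresorcinol | COc1cc(O)cc(O)c1 | starting material
2 | 1-methoxy-3,5-bis(methoxymethoxy)benzene | COCOc1cc(OC)cc(OCOC)c1 | intermediate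
3 | [4-methoxy-2,6-bis(methoxymethoxy)phenyl]lithium | [Li]c1c(OCOC)cc(OC)cc1OCOC | intermediate (not isolated)
4 | 2-iodo-5-methoxy-1,3-bis(methoxymethoxy)benzene | COCOc1cc(OC)cc(OCOC)c1I | intermediate
5 | 2-bromo-3-methylanisole | COc1cccc(C)c1Br | starting material
6 | 2-(4-bromo-3-methoxy-5-methylphenyl)-4,4,5,5-tetramethyl-1,3,2-dioxaborolane | COc1cc(B2OC(C)(C)C(C)(C)O2)cc(C)c1Br | intermediate (not isolated)
7 | 4-bromo-3-methoxy-5-methylphenol | COc1cc(O)cc(C)c1Br | intermediate
8 | 5-(benzyloxy)-2-bromo-1-methoxy-3-methylbenzene | COc1cc(OCc2ccccc2)cc(C)c1Br | intermediate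
9 | [4-(benzyloxy)-2-methoxy-6-methylphenyl]lithium | [Li]c1c(C)cc(OCc2ccccc2)cc1OC | intermediate (not isolated)
10 | lithium [4-(benzyloxy)-2-methoxy-6-methylphenyl]tri(propan-2-yloxy)borate | [Li+].COc1cc(OCc2ccccc2)cc(C)c1[B-](OC(C)C)(OC(C)C)OC(C)C | intermediate (not isolated)
11 | [4-(benzyloxy)-2-methoxy-6-methylphenyl]boronic acid | COc1cc(OCc2ccccc2)cc(C)c1B(O)O | intermediate
12 | carbon monoxide | [C-]#[O+] | starting material
13 | [4-(benzyloxy)-2-methoxy-6-methylphenyl][4-methoxy-2,6-bis(methoxymethoxy)phenyl]methanone | COCOc1cc(OC)cc(OCOC)c1C(=O)c1c(C)cc(OCc2ccccc2)cc1OC | intermediate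
14 | [4-(benzyloxy)-2-methoxy-6-methylphenyl](2,6-dihydroxy-4-methoxyphenyl)methanone | COc1cc(O)c(C(=O)c2c(C)cc(OCc3ccccc3)cc2OC)c(O)c1 | intermediate
15 | [4-(benzyloxy)-2-methoxy-6-methylphenyl]{3-[(dimethylamino)methyl]-2,6-dihydroxy-4-methoxyphenyl}methanone | COc1cc(O)c(C(=O)c2c(C)cc(OCc3ccccc3)cc2OC)c(O)c1CN(C)C | intermediate
16 | orcinol (5-methylbenzene-1,3-diol) | Cc1cc(O)cc(O)c1 | starting material
17 | 1,3-bis(benzyloxy)-5-methylbenzene | Cc1cc(OCc2ccccc2)cc(OCc2ccccc2)c1 | intermediate
18 | 1,5-bis(benzyloxy)-2-bromo-3-methylbenzene | Cc1cc(OCc2ccccc2)cc(OCc2ccccc2)c1Br | intermediate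
19 | [2,4-bis(benzyloxy)-6-methylphenyl]lithium | [Li]c1c(C)cc(OCc2ccccc2)cc1OCc1ccccc1 | intermediate (not isolated)
20 | lithium [2,4-bis(benzyloxy)-6-methylphenyl]tri(propan-2-yloxy)borate | [Li+].Cc1cc(OCc2ccccc2)cc(OCc2ccccc2)c1[B-](OC(C)C)(OC(C)C)OC(C)C | intermediate (not isolated)
21 | [2,4-bis(benzyloxy)-6-methylphenyl]boronic acid | Cc1cc(OCc2ccccc2)cc(OCc2ccccc2)c1B(O)O | intermediate
22 | [2,4-bis(benzyloxy)-6-methylphenyl][4-methoxy-2,6-bis(methoxymethoxy)phenyl]methanone | COCOc1cc(OC)cc(OCOC)c1C(=O)c1c(C)cc(OCc2ccccc2)cc1OCc1ccccc1 | intermediate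
23 | [2,4-bis(benzyloxy)-6-methylphenyl](2,6-dihydroxy-4-methoxyphenyl)methanone | COc1cc(O)c(C(=O)c2c(C)cc(OCc3ccccc3)cc2OCc2ccccc2)c(O)c1 | intermediate
24 | 2-[4-(benzyloxy)-2-methoxy-6-methylbenzoyl]-3-hydroxy-5-methoxy-6-methylidenecyclohexa-2,4-dien-1-one (ortho-quinone methide) | C=C1C(=O)C(C(=O)c2c(C)cc(OCc3ccccc3)cc2OC)=C(O)C=C1OC | intermediate (not isolated)
25 | tri-O-benzyl target: the target with benzyl ethers on O4 and O6 of ring B and on O4 of ring B' | COc1cc(O)c(C(=O)c2c(C)cc(OCc3ccccc3)cc2OCc2ccccc2)c(O)c1Cc1c(OC)cc(O)c(C(=O)c2c(C)cc(OCc3ccccc3)cc2OC)c1O | intermediate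
26 | (3-{[3-(2,4-dihydroxy-6-methylbenzoyl)-2,4-dihydroxy-6-methoxyphenyl]methyl}-2,6-dihydroxy-4-methoxyphenyl)(4-hydroxy-2-methoxy-6-methylphenyl)methanone | COc1cc(O)c(C(=O)c2c(C)cc(O)cc2O)c(O)c1Cc1c(OC)cc(O)c(C(=O)c2c(C)cc(O)cc2OC)c1O | target

Total step count: 15.
Longest linear sequence: 8 steps (steps 3, 4, 5, 6, 7, 8, 14, 15).

Steps most likely to fail

Step 6 (key step). The ketone has four ortho substituents. Transmetalation of the di-ortho-substituted boronate onto the crowded aroyl–palladium complex may be slower than protodeboronation of 11 and than hydrolysis of the aroyl complex, and direct biaryl coupling may intrude if CO insertion lags. Fallback, setting out from 2 and 8 and coming back at 13: aryllithium 3 is generated from 2 as in step 2 and quenched with DMF (water work-up) to give 4-methoxy-2,6-bis(methoxymethoxy)benzaldehyde F1. Aryllithium 9, made from 8 with n-BuLi at −78 °C as in step 5, is added to F1 in THF to give the racemic diaryl carbinol [4-(benzyloxy)-2-methoxy-6-methylphenyl][4-methoxy-2,6-bis(methoxymethoxy)phenyl]methanol F2, whose stereocenter disappears in the next operation. Oxidation of F2 with Dess–Martin periodinane (NaHCO3, CH2Cl2, rt) gives ketone 13, where the route resumes at step 7.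

Step 12. The same coupling on the left half can fail in the same way, and the ortho benzyloxy group makes boronic acid 21 bulkier still, so transmetalation may stall and 21 may be lost by protodeboronation. Fallback, setting out from 18 and coming back at 22: aryllithium 19, made from 18 with n-BuLi at −78 °C, is added to the aldehyde F1 (prepared from 2 as described for step 6) to give the racemic carbinol [2,4-bis(benzyloxy)-6-methylphenyl][4-methoxy-2,6-bis(methoxymethoxy)phenyl]methanol F3. Dess–Martin oxidation of F3 gives ketone 22, and the route resumes at step 13.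

Step 14. The quinone methide may be captured by the free C2–H of a second molecule of 15 or of product 25 instead of by 23, giving right–right dimers and oligomers, and on long heating the new diarylmethane bond may re-ionise and scramble to the symmetrical dimers. Fallback, setting out from 14 and 23 and coming back at 25 (step 8 is then not needed): the preformed electrophile is given up for a one-pot three-component condensation. A solution of 14 and excess 23 in MeOH–dilute aqueous NaOH at 0 °C is treated with aqueous formaldehyde (one equivalent relative to 14). Hydroxymethylation of a free ring A or A' occurs, shown for 14 as [4-(benzyloxy)-2-methoxy-6-methylphenyl][2,6-dihydroxy-3-(hydroxymethyl)-4-methoxyphenyl]methanone F4 (not isolated). Loss of water gives the quinone methide 24, and capture by the other monomer gives 25. The two symmetrical dimers that form alongside carry two and four benzyl groups and should be separable from 25 by chromatography; the route resumes at step 15.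

Further compounds
F1 | step 6 | 4-methoxy-2,6-bis(methoxymethoxy)benzaldehyde | COCOc1cc(OC)cc(OCOC)c1C=O
F2 | step 6 | [4-(benzyloxy)-2-methoxy-6-methylphenyl][4-methoxy-2,6-bis(methoxymethoxy)phenyl]methanol (racemic) | COCOc1cc(OC)cc(OCOC)c1C(O)c1c(C)cc(OCc2ccccc2)cc1OC
F3 | step 12 | [2,4-bis(benzyloxy)-6-methylphenyl][4-methoxy-2,6-bis(methoxymethoxy)phenyl]methanol (racemic) | COCOc1cc(OC)cc(OCOC)c1C(O)c1c(C)cc(OCc2ccccc2)cc1OCc1ccccc1
F4 | step 14 | [4-(benzyloxy)-2-methoxy-6-methylphenyl][2,6-dihydroxy-3-(hydroxymethyl)-4-methoxyphenyl]methanone | COc1cc(O)c(C(=O)c2c(C)cc(OCc3ccccc3)cc2OC)c(O)c1CO
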